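All constants are made up; the flask was simulated.

    starting material + reagent → target (k1 = 2.21 /M/s)
    second substrate + reagent → second product (k2 = 1.79 /M/s)
    starting material + second substrate → cross product (k3 = 1.26 /M/s)
    2 reagent → homo dimer (k4 = 0.276 /M/s)
    reagent + target → over-reaction product (k5 = 0.680 /M/s)

Read side by side, the constants describe a race for the reagent, and you are asked what these flasks hold at the end:

| setting | midnight | spring | winter |
|---|---|---|---|
| starting material | 0.35 M | 0.35 M | 0.35 M |
| reagent | 0.270 M | 0.350 M | 0.210 M |
| second substrate | 0.350 M | 0.350 M | 0.350 M |
| time | 1.0 min | 1.0 min | 1.0 min |

1. which of the two there is more of at the end, midnight (target / cross product)
2. which of the two there is more of at the end, spring (target / cross product)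
3. which of the two there is more of at the end, winter (target / cross product)
4. target at the end, in percent of the starting material charged, midnight
5. target at the end, in percent of the starting material charged, spring
6. target at the end, in percent of the starting material charged, winter

- where a step has two of a species, its rate is k times that concentration squared, and two are used at each turn
- run time (midnight): 1.0 min

Ask first what the end state must be. The reagent is the limiting reagent: its largest charge, 0.350 M in spring, is less than the 0.700 M of substrates it can meet. Its lifetime against those substrates as charged is 0.714 s, far shorter than the 1.0 min of the run, so I count its whole charge as used and ask where it went.

In spring the gross share, the reagent taken by the starting material over the reagent taken by its outlets at the start, with two reagent lost at each dimer turn, is 48.6 %. Over-reaction then acts on both sides of the ledger, using a reagent and destroying a target. So I put target at the level the gross share implies and hold it there throughout, a deliberate overcharge, with the starting material held at its charge as well. That gives 38.5 %, and this net share, target gained per reagent used, is the number to carry. Multiplied by the reagent as a fraction of the charge, it gives 38.5 % of target in spring.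

The same reckoning gives net shares of 41.6 % at midnight and 44.1 % in winter, so target of 32.1 % and 26.5 %. Scoring the cross product with what target leaves as a ceiling, I expect cross product at midnight, cross product in spring and cross product in winter.

The forecast names cross product for midnight, cross product for spring and cross product for winter, with target at 29.5 %, 35 % and 24 %, “more reagent raising target yield less than proportionally”. In spring my figure stands higher than its own.

The simulation gives target 31.8 %, 37.4 % and 26.5 % against cross product 62.2 %, 53.9 % and 68.9 % at midnight, in spring and in winter. The forecast held on each answer, and spring's target reads 37.4 % after 10.0 min as well.

The difference in reagent charge is the main reason spring's target stands above winter's: with that difference taken away, the spring flask ends at 26.5 %, not 37.4 %. Over-reaction is a part of what holds spring's target down: with that step struck out, the spring flask ends at 47.9 %. In the reckoning the net share then returns to the gross share, and their gap on the spring charge is 10 percentage points, beside a simulated loss of 10 points. On the midnight flask recharged with 0.59 M of starting material, the net share times its 0.458 equiv of reagent gives 24.8 %, and that flask ends at 26.9 % of target, with 24 % of its starting material still unbound.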